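**Plan**
1. Endgame first: the C2 propionate and C13 ketone go back to a C2 ketone and a silylated C13 alcohol. Ring B (ten-membered) is then cut at C3–C4 by a retro-Claisen, possible because the C2 oxygen lies γ,δ to the Z C5=C6 alkene (C2(=O)–C3–C4–C5(Me)=C6).
2. This places the C2 oxygen on C6 and gives a 2-methyleneoxocane (O, C2, C1, C10, C9, C8, C7, C6), an eight-membered ether absent from the target, fused to cyclohexene ring A at C1–C10 and to butenolide ring C at C7–C8. It is opened at C2–O to a C1 ethynyl group and a C6 allylic alcohol.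
3. Further cuts: C6–C7 (vinylogous Mukaiyama aldol with methacrolein) and C8–C9 (B-alkyl Suzuki–Miyaura coupling with 3-methyltetronic acid triflate); ring A comes from (R)-carvone.
4. Forward: ring A is dressed (C1 quaternary centre, C14 acetate, C13 oxygen, C10 methylene, C2≡C3), ring C is coupled on and extended by C4–C6, the eight-membered ether is closed and expanded in one flask to ring B, then C2 is reduced and acylated and C13 oxidised.
5. Stereochemistry: C14 from (R)-carvone via a retentive Criegee rearrangement; C1 by methylation anti to isopropenyl; C10 by hydroboration anti to the C1 methyl; C7 by a catalyst-controlled aldol; 5Z by the chair Claisen transition state of the bicyclic ether (C6 is erased there); C2 by CBS reduction.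

Key step: step 16

Remark (numbering): locants are those of the target skeleton: C1 quaternary carbon (methyl C15), C2 propionyloxy carbon, C5 (methyl C16)=C6, C7 lactone carbinol, C8=C17 (methyl C18)–C19(=O), C9 methylene, C10 ring-fusion CH, C11 (methyl C20)=C12, C13 ketone, C14 acetoxy carbon.
Remark (assumption): the configuration at C13 in 8–26 is of no consequence because C13 is oxidised in step 20; the 13,14-cis isomer expected from the Luche reduction is drawn.

Step 1
Reactants: 1 (R)-(−)-carvone
Product: 2 (Z)-hydroxymethylene ketone (enol form of the C1-formyl ketone)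
Conditions: NaH, HCO2Et, cat. EtOH, Et2O, 0 °C → rt; aq. HCl
Reagents that add atoms: ethyl formate (CCOC=O)
Why: Crossed Claisen condensation (formylation): C1 is the only enolisable α-carbon of the enone and the reaction is driven by formation of the β-oxo aldehyde enolate, so no stereocentre is set.

Step 2
Reactants: 2 hydroxymethylene ketone
Product: 3 keto aldehyde (C1 bears methyl trans and formyl cis to the C14 isopropenyl group)
Conditions: MeI, K2CO3, acetone, rt → 50 °C
Reagents that add atoms: iodomethane (CI)
Why: C-alkylation of the chelated β-oxo aldehyde enolate (classical methylation of a hydroxymethylene ketone), in which iodomethane approaches C1 on the face opposite the adjacent isopropenyl group and so sets the quaternary centre.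

Step 3
Reactants: 3 keto aldehyde
Product: 4 ethynyl ketone
Conditions: (MeO)2P(O)CHN2, KOtBu, THF, −78 °C → rt
Reagents that add atoms: dimethyl (diazomethyl)phosphonate (COP(=O)(OC)C=[N+]=[N-])
Why: Seyferth–Gilbert homologation: the phosphonate anion olefinates the aldehyde in preference to the hindered conjugated C10 ketone, and the alkylidene carbene formed on loss of nitrogen gives the terminal alkyne by 1,2-hydrogen shift without touching the quaternary centre.

Step 4
Reactants: 4 ethynyl ketone
Product: 6 C14 acetate (acetoxy cis to ethynyl), via methoxy hydroperoxide 5 (not isolated)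
Conditions: O3, CH2Cl2/MeOH, NaHCO3, −78 °C (indicator end point); then Ac2O, Et3N, DMAP (cat.), 0 °C → rt
Reagents that add atoms: ozone (O=[O+][O-]); methanol (CO)
Why: Ozonolysis in methanol followed by Criegee rearrangement: ozone takes the electron-rich 1,1-disubstituted alkene in preference to the enone and the alkyne, and in the peracetate of 5 carbon C14 migrates to oxygen with retention, so the isopropenyl carbon and its methyl become the acetyl group of the C14 acetate (acetic anhydride only activates) and the carvone centre is kept.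

Step 5
Reactants: 6 C14 acetate
Product: 7 ene-1,4-dione (C10 and C13 ketones)
Conditions: Rh2(cap)4 (dirhodium tetracaprolactamate, 1 mol %), t-BuOOH (70 % aq), ClCH2CH2Cl, 40 °C
Reagents that add atoms: tert-butyl hydroperoxide (CC(C)(C)OO)
Why: Radical allylic oxidation of an enone to the ene-1,4-dione by tert-butylperoxyl radicals under dirhodium catalysis: C13 is the only γ-methylene because C1 is quaternary, and no stereocentre is involved.

Step 6
Reactants: 7 ene-dione
Product: 8 C13 allylic alcohol (13,14-cis)
Conditions: NaBH4, CeCl3·7H2O, MeOH, −78 °C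
Reagents that add atoms: none
Why: Luche reduction: the C13 carbonyl is reduced in 1,2 fashion much faster than the C10 carbonyl, which is flanked by the quaternary C1 and the methylated C11, and hydride is expected anti to the C14 acetoxy group (Felkin–Anh) to give the 13,14-cis alcohol, a centre removed again in step 20.

Step 7
Reactants: 8 C13 alcohol
Product: 9 C13 TBS ether
Conditions: TBSCl, imidazole, DMF, rt
Reagents that add atoms: tert-butyldimethylsilyl chloride (CC(C)(C)[Si](C)(C)Cl)
Why: Standard silylation of a secondary allylic alcohol, which also blocks migration of the neighbouring C14 acetate.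

Step 8
Reactants: 9 C13 TBS ether
Product: 10 diene with C10 exocyclic methylene (C9)
Conditions: Zn, CH2Br2, TiCl4, THF/CH2Cl2, 0 °C → rt
Reagents that add atoms: dibromomethane (BrCBr)
Why: Takai–Lombardo methylenation: the non-basic, oxophilic zinc–titanium methylene reagent methylenates hindered ketones and leaves the acetate, the silyl ether and the alkyne alone.

Step 9
Reactants: 10 diene
Product: 11 TMS-alkynyl diene
Conditions: TMSOTf, Et3N, Zn(OTf)2 (10 mol %), CH2Cl2, rt
Reagents that add atoms: trimethylsilyl triflate (C[Si](C)(C)OS(=O)(=O)C(F)(F)F)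
Why: Zinc-acetylide-mediated C-silylation of a terminal alkyne under amine-base conditions that do not harm the acetate; the silyl group keeps the alkyne out of the hydroboration of step 12.

Step 10
Reactants: 12 ethyl 2-methylacetoacetate
Product: 14 3-methyltetronic acid, via bromo keto ester 13 (not isolated)
Conditions: Br2, CHCl3, 0 °C → rt; then neat, 110 °C
Reagents that add atoms: none
Why: Classical tetronic acid synthesis: the kinetic α-bromide isomerises under HBr to the γ-bromo keto ester 13, whose ester oxygen displaces bromide on heating with loss of bromoethane.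

Step 11
Reactants: 14 3-methyltetronic acid
Product: 15 3-methyltetronic acid triflate
Conditions: Tf2O, Et3N, CH2Cl2, −78 °C
Reagents that add atoms: triflic anhydride (O=S(=O)(OS(=O)(=O)C(F)(F)F)C(F)(F)F)
Why: O-Sulfonylation of the vinylogous acid gives the vinylogous acyl triflate, a reactive partner for cross-coupling.

Step 12
Reactants: 11 TMS-alkynyl diene; 15 triflate
Product: 17 butenolide (C9 joined to C8; H-10 syn to the alkynyl group), via alkylborane 16 (not isolated)
Conditions: 9-BBN, THF, rt; then 15, Pd(dppf)Cl2 (5 mol %), AsPh3 (10 mol %), Cs2CO3, DMF/THF/H2O, rt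
Reagents that add atoms: none
Why: Hydroboration then B-alkyl Suzuki–Miyaura coupling: 9-BBN adds boron to the exocyclic C9 and hydrogen to C10 on the face opposite the pseudoaxial C1 methyl (the slim alkynyl group lies in the ring plane and the cis 13-silyloxy group disfavours the other half-chair), which sets C10, and the primary alkylborane then couples with the vinyl triflate to form C8–C9.

Step 13
Reactants: 17 butenolide
Product: 18 2-silyloxyfuran
Conditions: TBSOTf, Et3N, CH2Cl2, 0 °C
Reagents that add atoms: tert-butyldimethylsilyl triflate (CC(C)(C)[Si](C)(C)OS(=O)(=O)C(F)(F)F)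
Why: Soft enolisation of the butenolide at C7 by silyl triflate and amine gives the aromatic 2-silyloxyfuran; the acetate is not enolised under these conditions.

Step 14
Reactants: 18 2-silyloxyfuran; 19 methacrolein
Product: 20 aldol adduct (C7 as in the target; C6 carbinol anti to the C7 oxygen)
Conditions: SiCl4, (S,S)-bisphosphoramide from (S)-N,N'-dimethyl-1,1'-binaphthyl-2,2'-diamine with a pentane-1,5-diyl linker (5 mol %), iPr2NEt (10 mol %), CH2Cl2, −78 °C
Reagents that add atoms: none
Why: Lewis-base-catalysed vinylogous Mukaiyama aldol: the phosphoramide-bound trichlorosilyl cation activates the enal and C7 of the furan adds to the Si face of the aldehyde in the anti mode typical of this catalyst system, which sets C7 and C6 under catalyst control because the ring A centres are remote (the sense is assigned by analogy; the antipodal catalyst is used if it proves opposite).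

Step 15
Reactants: 20 aldol adduct
Product: 21 alkynol (free C2≡C3–H; C6 OH)
Conditions: AgNO3 (10 mol %), MeOH/H2O/CH2Cl2, rt
Reagents that add atoms: none
Why: Silver-catalysed protodesilylation is selective for the C(sp)–Si bond over the silyl ether and runs under neutral conditions, so the acetate stays and C7 is not epimerised.

Step 16
Reactants: 21 alkynol
Product: 23 ten-membered ketone (C2 ketone; 5Z alkene), via 2-methyleneoxocane 22 (not isolated)
Conditions: (IPr)AuNTf2 (5 mol %; IPr = 1,3-bis(2,6-diisopropylphenyl)imidazol-2-ylidene), 4 Å MS, toluene (0.002 M), 50 °C; then Et3N (10 mol %), 110 °C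
Reagents that add atoms: none
Why: Proposed new method: the cationic monovalent gold complex binds the terminal alkyne, the C6 hydroxyl adds to the internal carbon C2 and protodeauration gives the 2-methyleneoxocane 22, whose allyl vinyl ether unit C3=C2–O–C6–C5=C4 then undergoes a thermal [3,3]-sigmatropic shift that forms C3–C4, breaks O–C6 and leaves the C2 ketone and the C5=C6 alkene. The closest known reactions are the gold-catalysed intermolecular hydroalkoxylation of alkynes by allylic alcohols with in situ Claisen rearrangement and the Claisen ring expansion of 2-methylene-ω-alkenyl cyclic ethers; what is new is the ring-closing hydroalkoxylation to an eight-membered enol ether. The temporary oxocane closes in the 8-exo-dig mode, helped by the trans-diequatorial C2 and C9 arms on ring A and the planar butenolide carbon C8, and ring B is then closed by ring expansion through a six-membered chair transition state bridged from C2 to C6 by C1–C10–C9–C8–C7. No stereocentre is formed and C6 is erased, so either C6 epimer can give 23; the 5Z geometry follows because the five-atom bridge can span C1 and C7 only when C7 is pseudoaxial (inside) in the chair, while the boat that would lead to 5E eclipses the C5 methyl with the quaternary C1. The step needs intramolecular over intermolecular addition (high dilution, sieves against hydration), Markovnikov regiochemistry (normal for a terminal alkyl alkyne) and no enyne cycloisomerisation with C11=C12 (the equatorial alkynyl group is anti to C10–C11 and cannot reach it).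

Step 17
Reactants: 23 ten-membered ketone
Product: 24 (2S)-alcohol
Conditions: (R)-2-methyl-CBS-oxazaborolidine (0.5 equiv), catecholborane, toluene, −78 → −40 °C
Reagents that add atoms: none
Why: Corey–Bakshi–Shibata reduction: the ketone is flanked by the quaternary C1 (large) and the C3 methylene (small), so reagent control by the (R)-oxazaborolidine should give the (2S)-alcohol, while catecholborane at low temperature leaves the alkenes, the lactone and the esters alone.

Step 18
Reactants: 24 (2S)-alcohol
Product: 25 C2 propionate
Conditions: (EtCO)2O, DMAP, Et3N, CH2Cl2, rt → 40 °C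
Reagents that add atoms: propionic anhydride (CCC(=O)OC(=O)CC)
Why: DMAP-catalysed acylation of the hindered secondary alcohol with the anhydride; no stereocentre changes.

Step 19
Reactants: 25 C2 propionate
Product: 26 C13 allylic alcohol
Conditions: HF·pyridine, THF/pyridine, 0 °C → rt
Reagents that add atoms: none
Why: Fluoride desilylation under acidic conditions avoids base-induced migration of the acetyl group from O14 to O13 and epimerisation at C7.

Step 20
Reactants: 26 C13 allylic alcohol
Product: 27 target CNP0109273.3
Conditions: Dess–Martin periodinane, NaHCO3, CH2Cl2, 0 °C → rt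
Reagents that add atoms: none
Why: Dess–Martin oxidation of the allylic alcohol to the enone under buffered, non-basic conditions, which removes the auxiliary C13 centre and leaves the α-acetoxy centre C14 and the lactone centre C7 unepimerised.

**Compound list**
1 | (R)-(−)-carvone | CC1=CC[C@H](CC1=O)C(C)=C | starting material
2 | (Z)-hydroxymethylene ketone of carvone (C1 =CH–OH, enol of the formyl ketone) | O/C=C1\C(=O)C(C)=CC[C@H]1C(C)=C | intermediate
3 | keto aldehyde: C1 methyl trans, C1 formyl cis to the C14 isopropenyl group | C[C@]1(C=O)C(=O)C(C)=CC[C@H]1C(C)=C | intermediate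
4 | ethynyl ketone (C1 ethynyl cis to isopropenyl) | C[C@]1(C#C)C(=O)C(C)=CC[C@H]1C(C)=C | intermediate
5 | methoxy hydroperoxide from ozonolysis of 4 in methanol (mixture at the new acetal carbon; not isolated) | C[C@]1(C#C)C(=O)C(C)=CC[C@H]1C(C)(OC)OO | intermediate
6 | C14 acetate: 5-acetoxy-6-ethynyl-2,6-dimethylcyclohex-2-enone, acetoxy cis to ethynyl | C[C@]1(C#C)C(=O)C(C)=CC[C@H]1OC(C)=O | intermediate
7 | ene-1,4-dione (C10 and C13 ketones) | C[C@]1(C#C)C(=O)C(C)=CC(=O)[C@H]1OC(C)=O | intermediate
8 | C13 allylic alcohol, 13,14-cis | C[C@]1(C#C)C(=O)C(C)=C[C@@H](O)[C@H]1OC(C)=O | intermediate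
9 | C13 TBS ether | C[C@]1(C#C)C(=O)C(C)=C[C@@H](O[Si](C)(C)C(C)(C)C)[C@H]1OC(C)=O | intermediate
10 | diene with C10 exocyclic methylene, free alkyne | C[C@]1(C#C)C(=C)C(C)=C[C@@H](O[Si](C)(C)C(C)(C)C)[C@H]1OC(C)=O | intermediate
11 | TMS-alkynyl diene | C[C@]1(C#C[Si](C)(C)C)C(=C)C(C)=C[C@@H](O[Si](C)(C)C(C)(C)C)[C@H]1OC(C)=O | intermediate
12 | ethyl 2-methylacetoacetate | CCOC(=O)C(C)C(C)=O | starting material
13 | ethyl 4-bromo-2-methyl-3-oxobutanoate (not isolated) | CCOC(=O)C(C)C(=O)CBr | intermediate
14 | 3-methyltetronic acid (4-hydroxy-3-methylfuran-2(5H)-one) | CC1=C(O)COC1=O | intermediate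
15 | 3-methyl-4-(triflyloxy)furan-2(5H)-one | CC1=C(OS(=O)(=O)C(F)(F)F)COC1=O | intermediate
16 | B-(C9-alkyl)-9-BBN borane, H-10 syn to the alkynyl group (not isolated) | C[C@]1(C#C[Si](C)(C)C)[C@H](CB2C3CCCC2CCC3)C(C)=C[C@@H](O[Si](C)(C)C(C)(C)C)[C@H]1OC(C)=O | intermediate
17 | butenolide: ring A with C9H2 joined to C8 of 3-methylfuran-2(5H)-one | C[C@]1(C#C[Si](C)(C)C)[C@H](CC2=C(C)C(=O)OC2)C(C)=C[C@@H](O[Si](C)(C)C(C)(C)C)[C@H]1OC(C)=O | intermediate
18 | 2-(TBS-oxy)-3-methylfuran with the ring A methylene at furan C4 | C[C@]1(C#C[Si](C)(C)C)[C@H](CC2=COC(O[Si](C)(C)C(C)(C)C)=C2C)C(C)=C[C@@H](O[Si](C)(C)C(C)(C)C)[C@H]1OC(C)=O | intermediate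
19 | methacrolein | CC(=C)C=O | starting material
20 | aldol adduct: C7 as in the target, C6 (R) carbinol anti, TMS-alkyne | C[C@]1(C#C[Si](C)(C)C)[C@H](CC2=C(C)C(=O)O[C@@H]2[C@H](O)C(C)=C)C(C)=C[C@@H](O[Si](C)(C)C(C)(C)C)[C@H]1OC(C)=O | intermediate
21 | alkynol: terminal alkyne on C1, allylic alcohol at C6 | C[C@]1(C#C)[C@H](CC2=C(C)C(=O)O[C@@H]2[C@H](O)C(C)=C)C(C)=C[C@@H](O[Si](C)(C)C(C)(C)C)[C@H]1OC(C)=O | intermediate
22 | 2-methyleneoxocane (O bridges C2 and C6; isopropenyl on C6; not isolated) | C[C@]1(C(=C)O3)[C@H](CC2=C(C)C(=O)O[C@@H]2[C@H]3C(C)=C)C(C)=C[C@@H](O[Si](C)(C)C(C)(C)C)[C@H]1OC(C)=O | intermediate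
23 | ten-membered C2 ketone, 5Z, 13-OTBS, 14-OAc | O=C1CC/C(C)=C\[C@H]2OC(=O)C(C)=C2C[C@@H]2C(C)=C[C@@H](O[Si](C)(C)C(C)(C)C)[C@@H](OC(C)=O)[C@@]12C | intermediate
24 | (2S)-alcohol | O[C@H]1CC/C(C)=C\[C@H]2OC(=O)C(C)=C2C[C@@H]2C(C)=C[C@@H](O[Si](C)(C)C(C)(C)C)[C@@H](OC(C)=O)[C@@]12C | intermediate
25 | C2 propionate, 13-OTBS | CCC(=O)O[C@H]1CC/C(C)=C\[C@H]2OC(=O)C(C)=C2C[C@@H]2C(C)=C[C@@H](O[Si](C)(C)C(C)(C)C)[C@@H](OC(C)=O)[C@@]12C | intermediate
26 | C13 allylic alcohol | CCC(=O)O[C@H]1CC/C(C)=C\[C@H]2OC(=O)C(C)=C2C[C@@H]2C(C)=C[C@@H](O)[C@@H](OC(C)=O)[C@@]12C | intermediate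
27 | CNP0109273.3, (1R,2S,5Z,7R,10R,14S) | CCC(=O)O[C@H]1CC/C(C)=C\[C@H]2OC(=O)C(C)=C2C[C@@H]2C(C)=CC(=O)[C@@H](OC(C)=O)[C@@]12C | target

**Step count and risks**
Total: 20 steps. Longest linear sequence: 18 steps (steps 1–9 and 12–20 from (R)-carvone); steps 10–11 make the triflate.

Most likely to fail:

1. Step 16 (bears the label). The ring-closing O–H addition may be too slow at high dilution, so that hydration of the gold-bound alkyne or intermolecular addition takes over before the eight-membered ether forms. The fallback uses known reactions, sets out from 21 and returns at 22 and so at 23. Hydration of the alkyne with the same gold catalyst in wet dioxane gives the methyl ketone F1. EtSH and Zn(OTf)2 convert it into the diethyl dithioketal F2. AgClO4, NaHCO3, silica gel and 4 Å sieves in MeNO2 ionise one C–S bond and the C6 hydroxyl closes the eight-membered mixed O,S-ketal F3 (the hydroxy dithioketal cyclisation used for oxocenes). mCPBA at −78 °C gives the sulfoxide F4, which on warming in toluene with a little Et3N loses ethanesulfenic acid towards its only β-hydrogens (C3) to give 22; heating at 110 °C then gives 23.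

2. Step 14. The two faces of the 3,4-disubstituted silyloxyfuran may not be told apart well enough at C7, the resident centres being remote, so that C7 epimers form together.

3. Step 12. Hydroboration may occur from both faces of the hindered exocyclic diene, or transmetalation of the β-branched alkylborane may be slow while the triflate is hydrolysed by the base. The fallback sets out from 11 and 14 and returns at 17. Borane 16 is oxidised (NaBO3·4H2O) to the primary alcohol F5 and its 10-epimer F6, which are separated. F5 is converted with I2, PPh3 and imidazole into the iodide F7. Zinc insertion (Zn dust, LiCl, THF) gives the alkylzinc iodide F8. Negishi coupling (Pd(OAc)2, SPhos) with 4-bromo-3-methylfuran-2(5H)-one F9, made from 14 with oxalyl bromide and catalytic DMF, gives 17.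

**Further compounds**
F1 | step 16 | C2 methyl ketone (hydration product of 21) | C[C@]1(C(C)=O)[C@H](CC2=C(C)C(=O)O[C@@H]2[C@H](O)C(C)=C)C(C)=C[C@@H](O[Si](C)(C)C(C)(C)C)[C@H]1OC(C)=O
F2 | step 16 | C2 diethyl dithioketal | C[C@]1(C(C)(SCC)SCC)[C@H](CC2=C(C)C(=O)O[C@@H]2[C@H](O)C(C)=C)C(C)=C[C@@H](O[Si](C)(C)C(C)(C)C)[C@H]1OC(C)=O
F3 | step 16 | eight-membered mixed O,S-ketal (C2 epimers) | C[C@]1(C(C)(SCC)O3)[C@H](CC2=C(C)C(=O)O[C@@H]2[C@H]3C(C)=C)C(C)=C[C@@H](O[Si](C)(C)C(C)(C)C)[C@H]1OC(C)=O
F4 | step 16 | sulfoxide of F3 | C[C@]1(C(C)(S(=O)CC)O3)[C@H](CC2=C(C)C(=O)O[C@@H]2[C@H]3C(C)=C)C(C)=C[C@@H](O[Si](C)(C)C(C)(C)C)[C@H]1OC(C)=O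
F5 | step 12 | C9 primary alcohol, H-10 syn to alkynyl | C[C@]1(C#C[Si](C)(C)C)[C@H](CO)C(C)=C[C@@H](O[Si](C)(C)C(C)(C)C)[C@H]1OC(C)=O
F6 | step 12 | 10-epimer of F5 | C[C@]1(C#C[Si](C)(C)C)[C@@H](CO)C(C)=C[C@@H](O[Si](C)(C)C(C)(C)C)[C@H]1OC(C)=O
F7 | step 12 | C9 primary iodide | C[C@]1(C#C[Si](C)(C)C)[C@H](CI)C(C)=C[C@@H](O[Si](C)(C)C(C)(C)C)[C@H]1OC(C)=O
F8 | step 12 | C9 alkylzinc iodide | C[C@]1(C#C[Si](C)(C)C)[C@H](C[Zn]I)C(C)=C[C@@H](O[Si](C)(C)C(C)(C)C)[C@H]1OC(C)=O
F9 | step 12 | 4-bromo-3-methylfuran-2(5H)-one | CC1=C(Br)COC1=O
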